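The target in the larch run climbs in a straight line. On the candidate steps, solid substrate dissolves to starting material, which gives the target directly, while the isomer of the product comes by way of the other conformer.

| flask | solid substrate | remark | time |
|---|---|---|---|
| larch | 5.0 × 10⁻⁴ M | the very flask that is asked about, followed so far |  |
| flask | 5.0 × 10⁻⁴ M |  | 12 min |

larch run (percent of the solid substrate charged)

| time / min | isomer of the product / % | target / % |
|---|---|---|
| 0.500 | 1.2 | 5.0 |
| 0.833 | 0.7 | 7.4 |
| 1.50 | 1.6 | 15.6 |
| 3.00 | 2.2 | 31.4 |
| 6.00 | 5.5 | 62.5 |

(readings scatter by 0.5 percentage points)

- given per volume of solution although it is solid: solid substrate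
- candidate steps: starting material <-> other conformer; starting material -> target; other conformer -> isomer of the product; other conformer <-> third conformer; third conformer -> third product; other conformer -> decomposition product; other conformer <-> dormant form; solid substrate <-> starting material
- at the start none of the solid substrate is in solution

1. share of isomer of the product in isomer of the product plus target at 25 s
2. share of isomer of the product in isomer of the product plus target at 2.0 min
3. share of isomer of the product in isomer of the product plus target at 12 min
4. which of isomer of the product and target there is more of at 12 min

A rate that stays constant while the solid shrinks is zero-order in the solid. I read it as a steady level of dissolved starting material, and I look to that concentration, not to the solid charge. If both products draw on that level, its height cancels in the ratio of their rates. From the reading at 6.00 min, the target gains on average 0.104 min⁻¹ in fractions of the charge, and the isomer of the product gains 0.00917 min⁻¹. The isomer's rate over the sum of both rates is the branching share, a selectivity, 8.09 %. As a reading it carries 0.74 percentage points of scatter. The earliest share, 19.4 %, carries 8.1 points, so I set it aside. I commit to the branching share at each asked time, with the target ahead.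

The forecast gives 7.5 %, 8 % and 8.5 %, with the target ahead, and calls this “two products drawn from rapidly interconverting conformers”.

The flask gives 6.09 %, 7.39 % and 8.58 %, ending with 91.0 % target against 8.54 % isomer of the product.

    starting material ⇌ other conformer (K = 1.10, k = 0.0340 s⁻¹)
    starting material → target (k = 0.310 s⁻¹)
    other conformer → isomer of the product (k = 0.280 s⁻¹)
    other conformer ⇌ third conformer (K = 0.430, k = 0.120 s⁻¹)
    third conformer → third product (k = 0.0370 s⁻¹)
    other conformer → decomposition product (k = 1.70 × 10⁻⁴ s⁻¹)
    other conformer ⇌ dormant form (K = 6.80, k = 0.0890 s⁻¹)
    solid substrate ⇌ starting material, rate k8*(cs8 - [starting material]) while solid is left; crystals form when [starting material] > cs8 (solubility = 0.0200 mM, k = 0.0560 s⁻¹)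

My share, a reading, stands 2 points above the flask at 25 s and 0.5 points below it at 12 min. In the flask at 4.32 min, the half-life of starting material by its passing into target is 2.2 s. By the forward rate of its passing into other conformer alone, the half-life is longer, at 0.34 min. The neighbour flask, charged with 0.0020 M of solid substrate, still holds 65 % of its charge, solid or dissolved, at 12 min, and there my read 8.09 % stands against 8.35 %.

Readings and results are calculated with made-up constants; scatter was added.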